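**Plan**

- Retrosynthesis: the two acetates and the C5=C6 enal (Wittig) are removed first, then the C11=C12 alkene is cut (Julia–Kocienski, C12 sulfone plus a C8–C11 aldehyde), then C13–C14 (anti-crotylboration of a C14 aldehyde), and last the ring bond C2–C3.
- Enabling feature: in the ring C15–C1–C2–C3–C4 the C2 methyl and the C3 oxygen are adjacent and trans (a trans-2-methylcyclopentanol). This is the retron of a reductive 5-exo ketyl–olefin cyclisation of a C3 aldehyde onto an allyl group on C15.
- Forward: (R)-malate supplies C14, C15, C4 and C5; C3 is added by alkoxymethylation at C4 and C1–C2(–Me) by allylation at C15; SmI2 then closes the only carbocycle; the side chain is grown at C14 and the enal at C5.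
- Stereochemistry: C15 from (R)-malate (retained through the cis-dioxolanone), C4 by anti Fráter–Seebach alkylation, C2 and C3 in the chair-like cyclisation under control of C4 and C15, C13 and C14 by a reagent-controlled (E)-crotylborane, both alkenes E from the olefinations.

Key step: step 10

Remark: locants are those of the parent skeleton (ring C15–C1–C2–C3–C4; C5=C6(Me)–C7HO on C4; chain C14–C13(Me)–C12=C11–C10Me2–C9(=O)–C8H3 on C15). "Up" is the ring face carrying C15–O, C3–O and the C4 arm; the C2 methyl and C14 are "down". Dimethyl (R)-malate, a commercial ester of (R)-malic acid, is taken as the chiral starting material.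

**Route**

Step 1
Reactants: 1 dimethyl (R)-malate; 2 benzyl chloromethyl ether
Product: 3 dimethyl (2S,3R)-2-[(benzyloxy)methyl]-3-hydroxybutanedioate (anti)
Conditions: LiN(SiMe3)2 (2.1 equiv), THF, −78 °C; then 2, −78 → −20 °C; aq. NH4Cl
Reagents that add atoms: none
Why: Fráter–Seebach alkylation: the chelated lithium alkoxide–enolate dianion should be alkylated to give the anti product, which sets C4 relative to C15, and the silylamide base leaves no nucleophilic amine to consume the chloromethyl ether.

Step 2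
Reactants: 3 dimethyl (2S,3R)-2-[(benzyloxy)methyl]-3-hydroxybutanedioate
Product: 4 (2S,3R)-2-[(benzyloxy)methyl]-3-hydroxybutanedioic acid
Conditions: LiOH·H2O (3 equiv), THF–H2O, 0 °C → rt; 1 M HCl to pH 2
Reagents that add atoms: lithium hydroxide, [Li+].[OH-]
Why: Saponification of both methyl esters at low temperature should neither epimerise C4 nor eliminate the β-benzyloxy group, because the carboxylate formed is hard to enolise.

Step 3
Reactants: 4 (2S,3R)-2-[(benzyloxy)methyl]-3-hydroxybutanedioic acid; 5 pivalaldehyde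
Product: 6 (2S)-3-(benzyloxy)-2-[(2R,4R)-2-tert-butyl-5-oxo-1,3-dioxolan-4-yl]propanoic acid (cis-dioxolanone)
Conditions: 5 (3 equiv), TsOH·H2O (cat.), H2SO4 (cat.), pentane, reflux, Dean–Stark trap
Reagents that add atoms: none
Why: Acid-catalysed acetalisation of the α-hydroxy acid under thermodynamic control should give the five-membered dioxolanone with tert-butyl cis to the C15 side chain (self-regeneration of stereocentres) and leave the C5 acid free.

Step 4
Reactants: 6 cis-dioxolanone acid; 7 allyl bromide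
Product: 8 (2S)-3-(benzyloxy)-2-[(2R,4R)-2-tert-butyl-5-oxo-4-(prop-2-en-1-yl)-1,3-dioxolan-4-yl]propanoic acid
Conditions: LiN(SiMe3)2 (2.2 equiv), THF, −78 °C; 7, −78 → −30 °C; cold 1 M HCl
Reagents that add atoms: none
Why: Enolate alkylation of the carboxylate–dioxolanone dianion should occur trans to the tert-butyl group, so allyl replaces the C15 hydrogen with retention and creates the quaternary centre, while the carboxylate shields C4–H from deprotonation.

Step 5
Reactants: 8 allylated dioxolanone acid
Product: 9 (2R,3S)-3-[(benzyloxy)methyl]-2-(prop-2-en-1-yl)butane-1,2,4-triol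
Conditions: LiAlH4 (excess), THF, 0 °C → reflux; H2O, aq. NaOH
Reagents that add atoms: none
Why: Hydride reduction cleaves the dioxolanone to the C14/C15 diol (the acetal carbon leaves as neopentyl alcohol) and reduces the C5 acid to the primary alcohol without touching the alkene, the benzyl ether or either stereocentre.

Step 6
Reactants: 9 triol
Product: 10 (2S)-3-(benzyloxy)-2-[(4R)-2,2-dimethyl-4-(prop-2-en-1-yl)-1,3-dioxolan-4-yl]propan-1-ol
Conditions: Me2C(OMe)2, PPTS (cat.), acetone, rt
Reagents that add atoms: 2,2-dimethoxypropane, COC(C)(C)OC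
Why: Thermodynamic ketalisation should select the five-membered C14/C15 acetonide, since the alternative 1,3-dioxane would force a substituent of the quaternary C15 into a 1,3-diaxial clash with an acetonide methyl, and so leaves only the C5 hydroxyl free.

Step 7
Reactants: 10 acetonide alcohol
Product: 11 {(2R)-3-(benzyloxy)-2-[(4R)-2,2-dimethyl-4-(prop-2-en-1-yl)-1,3-dioxolan-4-yl]propoxy}tri(propan-2-yl)silane
Conditions: TIPSCl, imidazole, DMAP (cat.), DMF, rt
Reagents that add atoms: chlorotri(propan-2-yl)silane, CC(C)[Si](Cl)(C(C)C)C(C)C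
Why: Silylation of the single primary alcohol; the triisopropylsilyl ether is chosen because it survives the dissolving-metal debenzylation and the later acidic acetonide cleavage.

Step 8
Reactants: 11 benzyl ether
Product: 12 (2R)-2-[(4R)-2,2-dimethyl-4-(prop-2-en-1-yl)-1,3-dioxolan-4-yl]-3-{[tri(propan-2-yl)silyl]oxy}propan-1-ol
Conditions: Na, NH3(l), THF, −78 °C; NH4Cl
Reagents that add atoms: none
Why: Birch-type reductive cleavage of the benzyl ether proceeds by electron transfer to the arene and should leave the isolated terminal alkene, the silyl ether and the acetonide untouched.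

Step 9
Reactants: 12 C3 alcohol
Product: 13 (2R)-2-[(4R)-2,2-dimethyl-4-(prop-2-en-1-yl)-1,3-dioxolan-4-yl]-3-{[tri(propan-2-yl)silyl]oxy}propanal (C3 aldehyde, C15 allyl)
Conditions: TEMPO (10 mol%), PhI(OAc)2, CH2Cl2, rt; used crude
Reagents that add atoms: none
Why: Oxoammonium (TEMPO) oxidation of the primary alcohol is non-basic, so C4 next to the new carbonyl should not epimerise and the β-silyloxy group should not eliminate.

Step 10
Reactants: 13 aldehyde with C15 allyl group
Product: 14 (5R,6S,7S,8R)-2,2,8-trimethyl-6-({[tri(propan-2-yl)silyl]oxy}methyl)-1,3-dioxaspiro[4.4]nonan-7-ol (C3–OH trans to the C2 methyl, cis to the C4 arm and to C15–O)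
Conditions: SmI2 (3 equiv, 0.1 M in THF), HMPA (12 equiv), t-BuOH (3 equiv), THF, 0 °C; 13 added over 4 h by syringe pump to a final concentration near 0.005 M
Reagents that add atoms: none
Why: Divalent samarium, made strongly reducing by HMPA, transfers one electron to the C3 aldehyde to give a samarium ketyl that adds to the internal carbon of the allyl group, and a second electron transfer turns the resulting primary radical into an organosamarium that t-BuOH protonates to the C2 methyl. The closest known reaction type is the SmI2–HMPA reductive ketyl–olefin cyclisation of unactivated olefinic ketones and aldehydes to 2-methylcyclopentanols. The ring C15–C1–C2–C3–C4 closes 5-exo-trig through a chair-like transition state, helped by the quaternary C15. C3 is set by the bulky samarium alkoxide lying anti to the alkene, which places C3–O trans to the new methyl, and C2 is set in the same chair, where the C4 CH2OTIPS arm and the C14 methylene are pseudo-equatorial, so the methyl ends trans to the C4 arm and cis to C14. The step needs cyclisation to outrun pinacol coupling and simple reduction, which slow addition at high dilution secures, and it needs C4 to survive, which the non-basic medium and the absence of any leaving group β to a radical or anionic centre secure.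

Step 11
Reactants: 14 cyclopentanol
Product: 15 (5R,6S,7S,8R)-2,2,8-trimethyl-6-({[tri(propan-2-yl)silyl]oxy}methyl)-1,3-dioxaspiro[4.4]nonan-7-yl benzoate
Conditions: BzCl, pyridine, DMAP (cat.), CH2Cl2, 0 °C → rt
Reagents that add atoms: benzoyl chloride, O=C(Cl)c1ccccc1
Why: DMAP-catalysed acylation of the only free hydroxyl installs the C3 benzoate of the target with retention.

Step 12
Reactants: 15 benzoate acetonide
Product: 16 C14,C15-diol (cyclopentane with OH and CH2OH on C15, methyl on C2, benzoate on C3, CH2OTIPS on C4; ring configuration as in 14)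
Conditions: AcOH–H2O (4:1), 50 °C
Reagents that add atoms: none
Why: Acid hydrolysis of the acetonide frees the diol while the primary triisopropylsilyl ether and the benzoate, both stable to aqueous acetic acid, stay in place.

Step 13
Reactants: 16 diol
Product: 17 C14,C15-bis(triethylsilyl) ether of 16
Conditions: Et3SiOTf (2.5 equiv), 2,6-lutidine, CH2Cl2, −78 → 0 °C
Reagents that add atoms: triethylsilyl trifluoromethanesulfonate, CC[Si](CC)(CC)OS(=O)(=O)C(F)(F)F
Why: Silyl triflate silylation covers both the primary and the hindered tertiary hydroxyl, so the C15 alcohol is masked before the α-oxygenated aldehyde is made.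

Step 14
Reactants: 17 bis(triethylsilyl) ether
Product: 18 C14 aldehyde (1-formylcyclopentane with C15–OSiEt3; other groups as in 17)
Conditions: (COCl)2, DMSO, CH2Cl2, −78 → −30 °C; Et3N, → 0 °C
Reagents that add atoms: none
Why: Swern conditions convert a primary triethylsilyl ether directly into the aldehyde (desilylative activation by the chlorosulfonium salt) while tertiary triethylsilyl and triisopropylsilyl ethers are inert, which gives a non-enolisable α-silyloxy aldehyde.

Step 15
Reactants: 18 C14 aldehyde; 19 trans-2-butene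
Product: 21 anti-homoallylic alcohol (C14–OH R; C13–Me R; vinyl C12=C11; C15–OSiEt3), via borinic ester 20 (not isolated)
Conditions: 19, n-BuLi, KOt-Bu, THF, −78 → −45 °C; (+)-Ipc2BOMe, −78 °C; BF3·OEt2; 18, −78 °C; NaBO3·4H2O, THF–H2O, rt
Reagents that add atoms: none
Why: Brown crotylboration: the (E)-crotylborane reacts through a closed chair transition state, so the E geometry gives the anti C13/C14 relationship, and the isopinocampheyl groups derived from (−)-α-pinene should deliver the crotyl group to the Re face of the aldehyde under reagent control, which sets C14 and C13 as in the target.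

Step 16
Reactants: 21 homoallylic alcohol
Product: 22 C14,C15-bis(triethylsilyl) ether of 21
Conditions: Et3SiOTf, 2,6-lutidine, CH2Cl2, −78 → 0 °C
Reagents that add atoms: triethylsilyl trifluoromethanesulfonate, CC[Si](CC)(CC)OS(=O)(=O)C(F)(F)F
Why: Silylation of the hindered secondary C14 alcohol keeps its alkoxide from attacking the tetrazolyl sulfone in the later olefination.

Step 17
Reactants: 22 terminal alkene
Product: 24 C12 primary alcohol, via C12 aldehyde 23 (not isolated)
Conditions: O3, CH2Cl2–MeOH, −78 °C; NaBH4, −78 → 0 °C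
Reagents that add atoms: ozone, [O-][O+]=O
Why: Ozonolysis cleaves the only alkene and in situ borohydride reduction gives the C12 alcohol at once, so the α-methyl aldehyde has no time to epimerise at C13 and the benzoate is not reduced at this temperature.

Step 18
Reactants: 24 C12 alcohol
Product: 25 C12 (1-phenyl-1H-tetrazol-5-yl) sulfide
Conditions: 1-phenyl-1H-tetrazole-5-thiol, PPh3, DIAD, THF, 0 °C → rt
Reagents that add atoms: 1-phenyl-1H-tetrazole-5-thiol, Sc1nnnn1-c1ccccc1
Why: Mitsunobu thioetherification of the unhindered primary alcohol with the acidic heteroaryl thiol.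

Step 19
Reactants: 25 sulfide
Product: 26 C12 (1-phenyl-1H-tetrazol-5-yl) sulfone
Conditions: mCPBA (3 equiv), NaHCO3, CH2Cl2, 0 °C → rt
Reagents that add atoms: 3-chloroperoxybenzoic acid, OOC(=O)c1cccc(Cl)c1
Why: Peracid oxidation takes the sulfide through the sulfoxide to the sulfone; no alkene is present and the silyl ethers and benzoate are inert under buffered conditions.

Step 20
Reactants: 27 ethyl 2,2-dimethyl-3-oxobutanoate
Product: 28 ethyl 2-methyl-2-(2-methyl-1,3-dioxolan-2-yl)propanoate
Conditions: ethylene glycol, TsOH·H2O (cat.), toluene, reflux, Dean–Stark trap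
Reagents that add atoms: ethane-1,2-diol, OCCO
Why: Acid-catalysed ketalisation with removal of water protects the C9 ketone, which would otherwise be enolised or trigger retro-aldol cleavage of the alkoxide formed in the olefination.

Step 21
Reactants: 28 ketal ester
Product: 29 2-methyl-2-(2-methyl-1,3-dioxolan-2-yl)propan-1-ol
Conditions: LiAlH4, Et2O, 0 °C; H2O, aq. NaOH
Reagents that add atoms: none
Why: Hydride reduction of the hindered ester to the neopentyl alcohol; the ketal is inert to hydride.

Step 22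
Reactants: 29 ketal alcohol
Product: 30 2-methyl-2-(2-methyl-1,3-dioxolan-2-yl)propanal
Conditions: TEMPO (10 mol%), PhI(OAc)2, CH2Cl2, rt
Reagents that add atoms: none
Why: Oxoammonium (TEMPO) oxidation of the primary alcohol gives a non-enolisable α-quaternary aldehyde that cannot over-oxidise under these conditions.

Step 23
Reactants: 26 C12 sulfone; 30 α-quaternary aldehyde
Product: 31 (E)-C11=C12 alkene with C9 dioxolane, C14/C15 triethylsilyl ethers, C3 benzoate and C5 triisopropylsilyl ether
Conditions: 26, KN(SiMe3)2, DME, −60 °C; 30, −60 °C → rt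
Reagents that add atoms: none
Why: Julia–Kocienski olefination: the metalated tetrazolyl sulfone adds to the non-enolisable aldehyde, Smiles rearrangement and loss of SO2 and the tetrazolone give the alkene, and the anti adduct favoured with potassium in DME between two branched carbons should give the E isomer.

Step 24
Reactants: 31 protected alkene
Product: 32 C5,C14,C15-triol C9-ketone (C3 benzoate retained)
Conditions: 3 M aq. HCl, THF, rt → 40 °C
Reagents that add atoms: water, O
Why: Aqueous acid hydrolyses the dioxolane to the ketone and cleaves the two triethylsilyl ethers and the primary triisopropylsilyl ether in one operation; the benzoate resists these conditions and the β,γ-unsaturated ketone cannot move into conjugation because C10 is quaternary.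

Step 25
Reactants: 32 triol ketone
Product: 33 C5 aldehyde (C14,C15-diol)
Conditions: TEMPO (10 mol%), NCS, Bu4NCl, CH2Cl2–aq. NaHCO3/K2CO3 buffer (pH 8.6), rt
Reagents that add atoms: none
Why: TEMPO/N-chlorosuccinimide oxidation is selective for the primary C5 alcohol over the hindered secondary C14 and tertiary C15 alcohols and does not cleave the vicinal diol.

Step 26
Reactants: 33 C5 aldehyde; 34 2-(triphenylphosphoranylidene)propanal
Product: 35 (E)-enal C5=C6(Me)–C7HO with free C14,C15-diol
Conditions: 34 (3 equiv), toluene, 80 °C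
Reagents that add atoms: none
Why: Wittig reaction with the formyl-stabilised ylide gives the (E)-2-methyl enal, and the weakly basic ylide should spare the C4 centre and the β-acyloxy and β-hydroxy groups and ignore the hindered C9 ketone.

Step 27
Reactants: 35 enal diol
Product: 36 target, CNP0489076.2 (C14 and C15 acetates, C3 benzoate)
Conditions: Ac2O, Et3N, DMAP (2 equiv), CH2Cl2, rt → 40 °C
Reagents that add atoms: acetic anhydride, CC(=O)OC(C)=O
Why: DMAP-catalysed acetylation esterifies the secondary C14 alcohol quickly and, with excess reagent and gentle warming, the tertiary C15 alcohol, with no change at any stereocentre.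

**Compound list**

1 | dimethyl (R)-malate | COC(=O)C[C@@H](O)C(=O)OC | starting material
2 | benzyl chloromethyl ether | ClCOCc1ccccc1 | starting material
3 | dimethyl (2S,3R)-2-[(benzyloxy)methyl]-3-hydroxybutanedioate | COC(=O)[C@H](O)[C@H](COCc1ccccc1)C(=O)OC | intermediate
4 | (2S,3R)-2-[(benzyloxy)methyl]-3-hydroxybutanedioic acid | OC(=O)[C@H](O)[C@H](COCc1ccccc1)C(O)=O | intermediate
5 | pivalaldehyde | CC(C)(C)C=O | starting material
6 | (2S)-3-(benzyloxy)-2-[(2R,4R)-2-tert-butyl-5-oxo-1,3-dioxolan-4-yl]propanoic acid | CC(C)(C)[C@H]1OC(=O)[C@H](O1)[C@H](COCc2ccccc2)C(O)=O | intermediate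
7 | allyl bromide | C=CCBr | starting material
8 | (2S)-3-(benzyloxy)-2-[(2R,4R)-2-tert-butyl-5-oxo-4-(prop-2-en-1-yl)-1,3-dioxolan-4-yl]propanoic acid | CC(C)(C)[C@H]1OC(=O)[C@@](O1)(CC=C)[C@H](COCc2ccccc2)C(O)=O | intermediate
9 | (2R,3S)-3-[(benzyloxy)methyl]-2-(prop-2-en-1-yl)butane-1,2,4-triol | OC[C@@](O)(CC=C)[C@H](COCc1ccccc1)CO | intermediate
10 | (2S)-3-(benzyloxy)-2-[(4R)-2,2-dimethyl-4-(prop-2-en-1-yl)-1,3-dioxolan-4-yl]propan-1-ol | CC1(C)OC[C@@](O1)(CC=C)[C@H](COCc2ccccc2)CO | intermediate
11 | {(2R)-3-(benzyloxy)-2-[(4R)-2,2-dimethyl-4-(prop-2-en-1-yl)-1,3-dioxolan-4-yl]propoxy}tri(propan-2-yl)silane | CC1(C)OC[C@@](O1)(CC=C)[C@H](COCc2ccccc2)CO[Si](C(C)C)(C(C)C)C(C)C | intermediate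
12 | (2R)-2-[(4R)-2,2-dimethyl-4-(prop-2-en-1-yl)-1,3-dioxolan-4-yl]-3-{[tri(propan-2-yl)silyl]oxy}propan-1-ol | CC1(C)OC[C@@](O1)(CC=C)[C@H](CO)CO[Si](C(C)C)(C(C)C)C(C)C | intermediate
13 | (2R)-2-[(4R)-2,2-dimethyl-4-(prop-2-en-1-yl)-1,3-dioxolan-4-yl]-3-{[tri(propan-2-yl)silyl]oxy}propanal | CC1(C)OC[C@@](O1)(CC=C)[C@H](C=O)CO[Si](C(C)C)(C(C)C)C(C)C | intermediate
14 | (5R,6S,7S,8R)-2,2,8-trimethyl-6-({[tri(propan-2-yl)silyl]oxy}methyl)-1,3-dioxaspiro[4.4]nonan-7-ol | CC1(C)OC[C@@]2(O1)C[C@@H](C)[C@H](O)[C@@H]2CO[Si](C(C)C)(C(C)C)C(C)C | intermediate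
15 | C3 benzoate of 14 | CC1(C)OC[C@@]2(O1)C[C@@H](C)[C@H](OC(=O)c3ccccc3)[C@@H]2CO[Si](C(C)C)(C(C)C)C(C)C | intermediate
16 | C14,C15-diol, C3 benzoate, C5 triisopropylsilyl ether | OC[C@@]1(O)C[C@@H](C)[C@H](OC(=O)c2ccccc2)[C@@H]1CO[Si](C(C)C)(C(C)C)C(C)C | intermediate
17 | C14,C15-bis(triethylsilyl) ether of 16 | CC[Si](CC)(CC)OC[C@@]1(O[Si](CC)(CC)CC)C[C@@H](C)[C@H](OC(=O)c2ccccc2)[C@@H]1CO[Si](C(C)C)(C(C)C)C(C)C | intermediate
18 | C14 aldehyde with C15–OSiEt3 | O=C[C@@]1(O[Si](CC)(CC)CC)C[C@@H](C)[C@H](OC(=O)c2ccccc2)[C@@H]1CO[Si](C(C)C)(C(C)C)C(C)C | intermediate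
19 | trans-2-butene | C/C=C/C | starting material
20 | diisopinocampheylborinic ester of 21 at O14 | C=C[C@@H](C)[C@@H](OB([C@H]1C[C@H]2C[C@@H]([C@@H]1C)C2(C)C)[C@H]1C[C@H]2C[C@@H]([C@@H]1C)C2(C)C)[C@@]1(O[Si](CC)(CC)CC)C[C@@H](C)[C@H](OC(=O)c2ccccc2)[C@@H]1CO[Si](C(C)C)(C(C)C)C(C)C | intermediate
21 | anti-homoallylic alcohol (14R,13R), C15–OSiEt3 | C=C[C@@H](C)[C@@H](O)[C@@]1(O[Si](CC)(CC)CC)C[C@@H](C)[C@H](OC(=O)c2ccccc2)[C@@H]1CO[Si](C(C)C)(C(C)C)C(C)C | intermediate
22 | C14,C15-bis(triethylsilyl) ether of 21 | C=C[C@@H](C)[C@@H](O[Si](CC)(CC)CC)[C@@]1(O[Si](CC)(CC)CC)C[C@@H](C)[C@H](OC(=O)c2ccccc2)[C@@H]1CO[Si](C(C)C)(C(C)C)C(C)C | intermediate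
23 | C12 aldehyde from ozonolysis of 22 | O=C[C@@H](C)[C@@H](O[Si](CC)(CC)CC)[C@@]1(O[Si](CC)(CC)CC)C[C@@H](C)[C@H](OC(=O)c2ccccc2)[C@@H]1CO[Si](C(C)C)(C(C)C)C(C)C | intermediate
24 | C12 primary alcohol | OC[C@@H](C)[C@@H](O[Si](CC)(CC)CC)[C@@]1(O[Si](CC)(CC)CC)C[C@@H](C)[C@H](OC(=O)c2ccccc2)[C@@H]1CO[Si](C(C)C)(C(C)C)C(C)C | intermediate
25 | C12 (1-phenyl-1H-tetrazol-5-yl) sulfide | c1ccc(cc1)-n1nnnc1SC[C@@H](C)[C@@H](O[Si](CC)(CC)CC)[C@@]1(O[Si](CC)(CC)CC)C[C@@H](C)[C@H](OC(=O)c2ccccc2)[C@@H]1CO[Si](C(C)C)(C(C)C)C(C)C | intermediate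
26 | C12 (1-phenyl-1H-tetrazol-5-yl) sulfone | c1ccc(cc1)-n1nnnc1S(=O)(=O)C[C@@H](C)[C@@H](O[Si](CC)(CC)CC)[C@@]1(O[Si](CC)(CC)CC)C[C@@H](C)[C@H](OC(=O)c2ccccc2)[C@@H]1CO[Si](C(C)C)(C(C)C)C(C)C | intermediate
27 | ethyl 2,2-dimethyl-3-oxobutanoate | CCOC(=O)C(C)(C)C(C)=O | starting material
28 | ethyl 2-methyl-2-(2-methyl-1,3-dioxolan-2-yl)propanoate | CCOC(=O)C(C)(C)C1(C)OCCO1 | intermediate
29 | 2-methyl-2-(2-methyl-1,3-dioxolan-2-yl)propan-1-ol | OCC(C)(C)C1(C)OCCO1 | intermediate
30 | 2-methyl-2-(2-methyl-1,3-dioxolan-2-yl)propanal | O=CC(C)(C)C1(C)OCCO1 | intermediate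
31 | (E)-C11=C12 alkene, fully protected (C9 dioxolane, C14/C15 OSiEt3, C3 OBz, C5 OTIPS) | CC1(OCCO1)C(C)(C)/C=C/[C@@H](C)[C@@H](O[Si](CC)(CC)CC)[C@@]1(O[Si](CC)(CC)CC)C[C@@H](C)[C@H](OC(=O)c2ccccc2)[C@@H]1CO[Si](C(C)C)(C(C)C)C(C)C | intermediate
32 | C5,C14,C15-triol C9-ketone, C3 benzoate | CC(=O)C(C)(C)/C=C/[C@@H](C)[C@@H](O)[C@@]1(O)C[C@@H](C)[C@H](OC(=O)c2ccccc2)[C@@H]1CO | intermediate
33 | C5 aldehyde, C14,C15-diol | CC(=O)C(C)(C)/C=C/[C@@H](C)[C@@H](O)[C@@]1(O)C[C@@H](C)[C@H](OC(=O)c2ccccc2)[C@@H]1C=O | intermediate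
34 | 2-(triphenylphosphoranylidene)propanal | CC(C=O)=P(c1ccccc1)(c1ccccc1)c1ccccc1 | starting material
35 | (E)-enal with free C14,C15-diol | CC(=O)C(C)(C)/C=C/[C@@H](C)[C@@H](O)[C@@]1(O)C[C@@H](C)[C@H](OC(=O)c2ccccc2)[C@@H]1/C=C(\C)C=O | intermediate
36 | CNP0489076.2 | CC(=O)O[C@H]([C@H](C)/C=C/C(C)(C)C(C)=O)[C@@]1(OC(C)=O)C[C@@H](C)[C@H](OC(=O)c2ccccc2)[C@@H]1/C=C(\C)C=O | target

**Step count**

Total: 27 steps. Longest linear sequence: 24 steps (steps 1–19 and 23–27, from dimethyl (R)-malate); steps 20–22 make the aldehyde 30 in a side branch.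

**Steps most likely to fail**

Step 10. The ketyl may dimerise (pinacol coupling) or be reduced further to the alcohol 12 before it adds to the unactivated alkene, and the facial preference at C3 may erode because the bulky samarium alkoxide must sit cis to the C4 arm. The fallback activates the acceptor and sets out from alcohol 12. Cross-metathesis with phenyl vinyl sulfone (second-generation Hoveyda–Grubbs catalyst, CH2Cl2, 40 °C) should give the (E)-vinyl sulfone alcohol F1, and TEMPO/PhI(OAc)2 oxidation the vinyl sulfone aldehyde F2. SmI2 in THF–MeOH at −78 °C should then close the same C2–C3 bond 5-exo onto the electron-poor alkene, a fast and anti-selective process that needs no HMPA, to give the sulfonylmethyl cyclopentanol F3. Reductive desulfonylation with Na(Hg) and Na2HPO4 in MeOH turns the CH2SO2Ph group into the C2 methyl and comes back to the route at 14.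

Step 15. Addition to the neopentyl α-silyloxy aldehyde may be slow, and the reagent has to override whatever facial bias the quaternary C15 exerts, so poor facial selectivity at C14/C13 is possible. The fallback replaces allylboration by a Marshall propargylation and sets out from aldehyde 18. The chiral allenylzinc made from (S)-but-3-yn-2-yl methanesulfonate (Pd(OAc)2, PPh3, Et2Zn, THF, −20 °C) adds through a cyclic transition state with net inversion at the propargylic carbon and should give the anti-homopropargylic alcohol F4 with C13 and C14 as required. Semihydrogenation (H2, Pd/CaCO3 poisoned with Pb(OAc)2, quinoline) comes back to the route at 21.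

Step 23. The branched sulfonyl anion may add too slowly to the neopentyl aldehyde, so that self-condensation of the tetrazolyl sulfone or loss of E selectivity takes over. The fallback is the stepwise Julia–Lythgoe olefination, which tolerates such hindered pairs, and sets out from alcohol 24. PhSSPh/Bu3P gives the C12 phenyl sulfide F5 and mCPBA the C12 phenyl sulfone F6. Deprotonation with LiN(iPr)2 (THF, −78 °C), addition to aldehyde 30 and trapping with Ac2O give the β-acetoxy sulfone F7 as a mixture at C11 and C12. Reductive elimination with SmI2/HMPA (or Na(Hg) in MeOH) should give the E alkene and comes back to the route at 31.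

**Further compounds**

F1 | step 10 | (E)-vinyl sulfone alcohol (12 with CH2CH=CHSO2Ph in place of allyl) | CC1(C)OC[C@@](O1)(C/C=C/S(=O)(=O)c2ccccc2)[C@H](CO)CO[Si](C(C)C)(C(C)C)C(C)C
F2 | step 10 | vinyl sulfone aldehyde | CC1(C)OC[C@@](O1)(C/C=C/S(=O)(=O)c2ccccc2)[C@H](C=O)CO[Si](C(C)C)(C(C)C)C(C)C
F3 | step 10 | sulfonylmethyl cyclopentanol (14 with CH2SO2Ph in place of the C2 methyl) | CC1(C)OC[C@@]2(O1)C[C@@H](CS(=O)(=O)c3ccccc3)[C@H](O)[C@@H]2CO[Si](C(C)C)(C(C)C)C(C)C
F4 | step 15 | anti-homopropargylic alcohol (21 with ethynyl in place of vinyl) | C#C[C@@H](C)[C@@H](O)[C@@]1(O[Si](CC)(CC)CC)C[C@@H](C)[C@H](OC(=O)c2ccccc2)[C@@H]1CO[Si](C(C)C)(C(C)C)C(C)C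
F5 | step 23 | C12 phenyl sulfide | c1ccccc1SC[C@@H](C)[C@@H](O[Si](CC)(CC)CC)[C@@]1(O[Si](CC)(CC)CC)C[C@@H](C)[C@H](OC(=O)c2ccccc2)[C@@H]1CO[Si](C(C)C)(C(C)C)C(C)C
F6 | step 23 | C12 phenyl sulfone | c1ccccc1S(=O)(=O)C[C@@H](C)[C@@H](O[Si](CC)(CC)CC)[C@@]1(O[Si](CC)(CC)CC)C[C@@H](C)[C@H](OC(=O)c2ccccc2)[C@@H]1CO[Si](C(C)C)(C(C)C)C(C)C
F7 | step 23 | β-acetoxy sulfone (C11 OAc, C12 SO2Ph, both centres mixed) | CC1(OCCO1)C(C)(C)C(OC(C)=O)C([C@@H](C)[C@@H](O[Si](CC)(CC)CC)[C@@]1(O[Si](CC)(CC)CC)C[C@@H](C)[C@H](OC(=O)c2ccccc2)[C@@H]1CO[Si](C(C)C)(C(C)C)C(C)C)S(=O)(=O)c1ccccc1
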